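Ring A of the chromone (C4a, C5, C6, C7, C8, C8a) is disconnected across C4a–C5 and C8–C8a. Its 1,3,5-oxygen pattern with the C6 methyl maps onto a 1,1-dimethoxy-2-methyl-3-silyloxybutadiene (C5–C8), while the C4a=C8a edge is one enone double bond of a 4-pyranone. A single Diels–Alder benzannulation builds ring A, and loss of p-toluenesulfenic acid and methanol aromatizes it with the C5 methyl ether and the C7 phenol already told apart. The dienophile is a 4-pyranone carrying the 4-methoxybenzyl group at C3 and a p-tolylsulfinyl activating and leaving group at C5. Duff formylation at C8 completes the target.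

Key step: step 8

Remark: the target has no stereocentre; the sulfinylpyranone is used racemic at sulfur, and sulfur is lost in the key step.

Step 1
Reactants: 1 4H-pyran-4-one
Product: 3 3,5-dibromo-4H-pyran-4-one, via 2,3,5,6-tetrabromooxan-4-one 2 (not isolated)
Conditions: Br2 (2.1 equiv), CH2Cl2, 0 °C to rt; then Et3N (2.5 equiv), 0 °C to rt
Reagents that add atoms: bromine, BrBr
Why: Bromine adds across each enol-ether-like C=C of the vinylogous ester (electrophilic attack at C3/C5, bromide capture at C2/C6) and the amine then removes HBr from each α-bromo ether unit, the classical addition–elimination α-bromination of chromones and 4-pyranones.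

Step 2
Reactants: 3 3,5-dibromo-4H-pyran-4-one; 4 4-methoxybenzyl chloride
Product: 6 3-bromo-5-(4-methoxybenzyl)-4H-pyran-4-one, via (4-methoxybenzyl)zinc chloride 5 (not isolated)
Conditions: 4 (1.0 equiv), Zn dust (1.5 equiv), LiCl (1.5 equiv), THF, 25 °C; then 3 (1.5 equiv), Pd(PPh3)4 (3 mol %), THF, 25 to 50 °C
Reagents that add atoms: none
Why: LiCl-assisted zinc insertion into the benzylic chloride gives a mild benzylzinc reagent for Negishi cross-coupling at one vinylic C–Br bond; it is kept limiting against excess symmetric dibromide, and the first benzyl group makes the remaining C–Br bond more electron-rich and slower in oxidative addition, so mono-coupling should dominate.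

Step 3
Reactants: 6 3-bromo-5-(4-methoxybenzyl)-4H-pyran-4-one; 7 4-methylbenzenethiol
Product: 8 3-(4-methoxybenzyl)-5-(p-tolylsulfanyl)-4H-pyran-4-one
Conditions: Pd2(dba)3 (2.5 mol %), Xantphos (5 mol %), iPr2NEt (2 equiv), 1,4-dioxane, 100 °C
Reagents that add atoms: none
Why: Palladium/Xantphos-catalysed C–S cross-coupling (Buchwald–Hartwig-type thioetherification) of a vinylic bromide with an arenethiol, run with a weak amine base so that little free thiolate is present and conjugate attack on the pyranone should not compete.

Step 4
Reactants: 8 3-(4-methoxybenzyl)-5-(p-tolylsulfanyl)-4H-pyran-4-one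
Product: 9 3-(4-methoxybenzyl)-5-(p-tolylsulfinyl)-4H-pyran-4-one (racemic at sulfur)
Conditions: mCPBA (1.0 equiv), CH2Cl2, −20 to 0 °C
Reagents that add atoms: 3-chloroperoxybenzoic acid (mCPBA), O=C(OO)c1cccc(Cl)c1
Why: Electrophilic oxygen transfer from one equivalent of peracid to the sulfide should stop at the sulfoxide at low temperature, the electron-poor pyranone alkenes and the anisole ring being inert; the sulfur stereocentre forms without control (racemic), which is immaterial because sulfur leaves in step 8.

Step 5
Reactants: 10 trimethyl orthopropionate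
Product: 11 1,1-dimethoxyprop-1-ene
Conditions: Me3SiOTf (1.05 equiv), iPr2NEt (1.2 equiv), CH2Cl2, −20 °C to rt; distillation
Reagents that add atoms: none
Why: The silyl triflate abstracts one methoxide to give the dimethoxycarbenium ion and the hindered amine removes the α-proton, the established silyl triflate/amine dealcoholation of acetals and orthoesters to enol ethers and ketene acetals.

Step 6
Reactants: 11 1,1-dimethoxyprop-1-ene; 12 acetyl chloride
Product: 13 4,4-dimethoxy-3-methylbut-3-en-2-one
Conditions: 11 (1.2 equiv), 12 (1.0 equiv), pyridine (1.2 equiv), CH2Cl2, 0 °C to rt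
Reagents that add atoms: none
Why: C-acylation of the nucleophilic ketene acetal by the N-acetylpyridinium ion and deprotonation of the resulting acylated dimethoxycarbenium ion give the push–pull acylketene acetal (ketene acetal acylation); pyridine is chosen over Et3N so that no ketene is generated from acetyl chloride.

Step 7
Reactants: 13 4,4-dimethoxy-3-methylbut-3-en-2-one
Product: 15 1,1-dimethoxy-2-methyl-3-(trimethylsilyloxy)buta-1,3-diene, via lithium dienolate 14 (not isolated)
Conditions: LiN(iPr)2 (1.1 equiv), THF, −78 °C; then Me3SiCl (1.2 equiv), −78 °C to rt; filtration under argon, bulb-to-bulb distillation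
Reagents that add atoms: chlorotrimethylsilane, C[Si](C)(C)Cl
Why: Kinetic deprotonation of the only enolizable position (the acetyl CH3) and O-silylation of the lithium dienolate give the 2-silyloxydiene, the standard silyl enol ether synthesis applied to a cross-conjugated enone.

Step 8
Reactants: 9 3-(4-methoxybenzyl)-5-(p-tolylsulfinyl)-4H-pyran-4-one (racemic at sulfur); 15 1,1-dimethoxy-2-methyl-3-(trimethylsilyloxy)buta-1,3-diene
Product: 19 7-hydroxy-5-methoxy-3-(4-methoxybenzyl)-6-methylchromen-4-one, via cis-fused cycloadduct 16 (not isolated), via dihydrochromenone ketal 17 (not isolated), via 7-silyl ether 18 (not isolated)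
Conditions: 15 (3 equiv), PhMe, 80 then 110 °C, sealed tube; then 1 M HCl, THF, rt
Reagents that add atoms: none
Why: A normal-electron-demand (4+2) cycloaddition joins the nucleophilic CH2 terminus of 15 to the oxygen-bearing β-carbon of the sulfinyl enone (C8–C8a) and the ketene acetal carbon to the sulfinyl-bearing α-carbon (C5–C4a), giving cis-fused 16 in which the sulfinyl group and H8a are syn. Thermal syn-elimination of p-toluenesulfenic acid then restores C4a=C8a (17), 1,4-loss of methanol from the C5 ketal and C8–H aromatizes ring A (18), and dilute acid frees the C7 phenol while the C5 methyl ether stays. The closest known reaction type is the Diels–Alder benzannulation of 1,1-dialkoxy-3-silyloxybutadienes with dienophiles that carry a leaving group (haloquinones, 3-sulfinyl and other 3-substituted chromones leading to xanthones), followed by eliminative aromatization. Ring A, a six-membered carbocycle, is closed intermolecularly by the cycloaddition itself, both ring bonds arising in one operation (if the addition is asynchronous, Michael-type C8–C8a bonding leads and the sulfinyl-stabilized enolate closes onto the dimethoxycarbenium carbon). No stereocentre survives, since the transient centres at C4a, C8a and sulfur are erased by the eliminations, and the one stereochemical requirement, the syn relation of sulfinyl and H8a, follows from suprafacial addition to the cyclic alkene. The step needs site selectivity and regioselectivity: only the sulfinyl-bearing C5=C6 alkene of 9 is doubly activated (ketone plus sulfoxide) whereas the benzyl-bearing C2=C3 alkene is a plain vinylogous ester, the polarization of the diene (nucleophilic C4) matches the electrophilic β-carbon, and the excess diene intercepts the sulfenic acid and methanol that are released.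

Step 9
Reactants: 19 7-hydroxy-5-methoxy-3-(4-methoxybenzyl)-6-methylchromen-4-one
Product: 21 7-hydroxy-5-methoxy-3-(4-methoxybenzyl)-6-methyl-4-oxo-4H-chromene-8-carbaldehyde, via C8 aldimine 20 (not isolated)
Conditions: hexamethylenetetramine (2 equiv), CF3CO2H, 80 °C; then 3 M HCl (aq), 60 °C
Reagents that add atoms: hexamethylenetetramine, C1N2CN3CN1CN(C2)C3; water, O
Why: Duff formylation, in which the iminium ion from protonated hexamethylenetetramine attacks C8 (the only unsubstituted carbon of ring A, ortho to the C7 phenol and to O1 and para to the C5 methoxy), the benzylic amine is oxidized by hydride transfer to aldimine 20 and aqueous acid hydrolyses it to the aldehyde; the less activated 4-alkylanisole ring and the electron-poor C2 should not react.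

Compound list
1 | 4H-pyran-4-one | O=c1ccocc1 | starting material
2 | 2,3,5,6-tetrabromooxan-4-one (mixture of diastereomers, not isolated) | O=C1C(Br)C(Br)OC(Br)C1Br | intermediate
3 | 3,5-dibromo-4H-pyran-4-one | O=c1c(Br)cocc1Br | intermediate
4 | 4-methoxybenzyl chloride | COc1ccc(CCl)cc1 | starting material
5 | (4-methoxybenzyl)zinc chloride (THF solution, not isolated) | COc1ccc(C[Zn]Cl)cc1 | intermediate
6 | 3-bromo-5-(4-methoxybenzyl)-4H-pyran-4-one | COc1ccc(Cc2cocc(Br)c2=O)cc1 | intermediate
7 | 4-methylbenzenethiol | Cc1ccc(S)cc1 | starting material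
8 | 3-(4-methoxybenzyl)-5-(p-tolylsulfanyl)-4H-pyran-4-one | COc1ccc(Cc2cocc(Sc3ccc(C)cc3)c2=O)cc1 | intermediate
9 | 3-(4-methoxybenzyl)-5-(p-tolylsulfinyl)-4H-pyran-4-one (racemic at sulfur) | COc1ccc(Cc2cocc(S(=O)c3ccc(C)cc3)c2=O)cc1 | intermediate
10 | trimethyl orthopropionate | CCC(OC)(OC)OC | starting material
11 | 1,1-dimethoxyprop-1-ene | CC=C(OC)OC | intermediate
12 | acetyl chloride | CC(=O)Cl | starting material
13 | 4,4-dimethoxy-3-methylbut-3-en-2-one | CC(=O)C(C)=C(OC)OC | intermediate
14 | lithium 4,4-dimethoxy-3-methylbuta-1,3-dien-2-olate (not isolated) | [Li+].[O-]C(=C)C(C)=C(OC)OC | intermediate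
15 | 1,1-dimethoxy-2-methyl-3-(trimethylsilyloxy)buta-1,3-diene | COC(OC)=C(C)C(=C)O[Si](C)(C)C | intermediate
16 | 5,5-dimethoxy-3-(4-methoxybenzyl)-6-methyl-4a-(p-tolylsulfinyl)-7-(trimethylsilyloxy)-4a,5,8,8a-tetrahydro-4H-chromen-4-one (cis-fused: sulfinyl on C4a and H on C8a on the same face; racemic, relative configuration shown; both sulfur epimers; not isolated) | COc1ccc(CC2=CO[C@@H]3CC(O[Si](C)(C)C)=C(C)C(OC)(OC)[C@]3(S(=O)c4ccc(C)cc4)C2=O)cc1 | intermediate
17 | 5,5-dimethoxy-3-(4-methoxybenzyl)-6-methyl-7-(trimethylsilyloxy)-5,8-dihydro-4H-chromen-4-one (not isolated) | COc1ccc(CC2=COC3=C(C2=O)C(OC)(OC)C(C)=C(O[Si](C)(C)C)C3)cc1 | intermediate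
18 | 5-methoxy-3-(4-methoxybenzyl)-6-methyl-7-(trimethylsilyloxy)chromen-4-one (not isolated) | COc1ccc(Cc2coc3cc(O[Si](C)(C)C)c(C)c(OC)c3c2=O)cc1 | intermediate
19 | 7-hydroxy-5-methoxy-3-(4-methoxybenzyl)-6-methylchromen-4-one | COc1ccc(Cc2coc3cc(O)c(C)c(OC)c3c2=O)cc1 | intermediate
20 | 7-hydroxy-8-(iminomethyl)-5-methoxy-3-(4-methoxybenzyl)-6-methylchromen-4-one (present as its trifluoroacetate salt, not isolated) | COc1ccc(Cc2coc3c(C=N)c(O)c(C)c(OC)c3c2=O)cc1 | intermediate
21 | 7-hydroxy-5-methoxy-3-(4-methoxybenzyl)-6-methyl-4-oxo-4H-chromene-8-carbaldehyde (CNP0177360.0) | COc1ccc(Cc2coc3c(C=O)c(O)c(C)c(OC)c3c2=O)cc1 | target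

Total step count: 9 steps.
Longest linear sequence: 6 steps (steps 1, 2, 3, 4, 8 and 9); the diene arm (steps 5 to 7) joins at step 8.

Steps most likely to fail

1. Step 8 (key step). The labile ketene-acetal diene may be consumed by protodesilylation, hydrolysis or sulfenylation by the released sulfenic acid and methanol faster than it adds to the push–pull-deactivated pyranone alkene. Partial hydrolysis of the C5 ketal before methanol is lost may also erode the C5 methyl ether. The fallback sets out from 9 and comes back at 19. It gives up the differentiation of the two oxygens by the diene and makes it with protecting groups instead: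
   - Commercial methyl 2-methylacetoacetate (CC(=O)C(C)C(=O)OC) is silylated (Me3SiCl, Et3N) to methyl 2-methyl-3-(trimethylsilyloxy)but-2-enoate F1.
   - Deprotonation and silylation (LiN(iPr)2, Me3SiCl, THF, −78 °C) give 1-methoxy-2-methyl-1,3-bis(trimethylsilyloxy)buta-1,3-diene F2, a robust diene that is easy to make in quantity and can be used in large excess.
   - Cycloaddition of F2 with 9 in toluene and acidic work-up should give, after loss of sulfenic acid and methanol, 5,7-dihydroxy-3-(4-methoxybenzyl)-6-methylchromen-4-one F3.
   - The non-chelated C7 hydroxyl is protected selectively (MOMCl, iPr2NEt, CH2Cl2, 0 °C) to give 5-hydroxy-7-(methoxymethoxy)-3-(4-methoxybenzyl)-6-methylchromen-4-one F4.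
   - The hydrogen-bonded C5 hydroxyl is methylated (MeI, K2CO3, DMF, 50 °C) to give 5-methoxy-7-(methoxymethoxy)-3-(4-methoxybenzyl)-6-methylchromen-4-one F5.
   - HCl in MeOH removes the acetal and gives 19.

2. Step 2. Over-coupling at the second C–Br bond and homocoupling of the benzylic zinc reagent may give a statistical mixture that is hard to separate. The fallback sets out from 3 and 7 and comes back at 9. It moves the desymmetrization to the C–S bond formation, where the first arylthio group, a stronger donor than benzyl, deactivates the remaining C–Br bond more strongly: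
   - 3 and 7 (0.9 equiv) under the conditions of step 3 give 3-bromo-5-(p-tolylsulfanyl)-4H-pyran-4-one F6.
   - Oxidation with mCPBA gives 3-bromo-5-(p-tolylsulfinyl)-4H-pyran-4-one F7.
   - Its single, sulfinyl-activated C–Br bond is coupled with the zinc reagent 5 (Negishi, Pd(PPh3)4, THF) to give 9 directly, with no possibility of double benzylation.

3. Step 6. The acylated dimethoxycarbenium ion may collapse by chloride-induced O-demethylation to the β-keto ester instead of losing a proton, and the ketene acetal may oligomerize under the acylating conditions. The fallback sets out from 12 and comes back at 13; it also makes step 5 unnecessary: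
   - Friedel–Crafts-type acylation of commercial 1,1-dichloroprop-1-ene (CC=C(Cl)Cl) with 12 (AlCl3, CH2Cl2, 0 °C) gives 4,4,4-trichloro-3-methylbutan-2-one F8.
   - F8 loses hydrogen chloride on distillation to give 4,4-dichloro-3-methylbut-3-en-2-one F9.
   - Two addition–elimination events with NaOMe (2 equiv, MeOH, 0 °C) replace both vinylic chlorides and give 13.

Further compounds
F1 | step 8 | methyl 2-methyl-3-(trimethylsilyloxy)but-2-enoate | COC(=O)C(C)=C(C)O[Si](C)(C)C
F2 | step 8 | 1-methoxy-2-methyl-1,3-bis(trimethylsilyloxy)buta-1,3-diene | COC(O[Si](C)(C)C)=C(C)C(=C)O[Si](C)(C)C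
F3 | step 8 | 5,7-dihydroxy-3-(4-methoxybenzyl)-6-methylchromen-4-one | COc1ccc(Cc2coc3cc(O)c(C)c(O)c3c2=O)cc1
F4 | step 8 | 5-hydroxy-7-(methoxymethoxy)-3-(4-methoxybenzyl)-6-methylchromen-4-one | COCOc1cc2occ(Cc3ccc(OC)cc3)c(=O)c2c(O)c1C
F5 | step 8 | 5-methoxy-7-(methoxymethoxy)-3-(4-methoxybenzyl)-6-methylchromen-4-one | COCOc1cc2occ(Cc3ccc(OC)cc3)c(=O)c2c(OC)c1C
F6 | step 2 | 3-bromo-5-(p-tolylsulfanyl)-4H-pyran-4-one | Cc1ccc(Sc2cocc(Br)c2=O)cc1
F7 | step 2 | 3-bromo-5-(p-tolylsulfinyl)-4H-pyran-4-one (racemic at sulfur) | Cc1ccc(S(=O)c2cocc(Br)c2=O)cc1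
F8 | step 6 | 4,4,4-trichloro-3-methylbutan-2-one (racemic) | CC(=O)C(C)C(Cl)(Cl)Cl
F9 | step 6 | 4,4-dichloro-3-methylbut-3-en-2-one | CC(=O)C(C)=C(Cl)Cl
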